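Compound numbers are those of the steps and of the compound list below. Locants are those of the target 21: unprimed for the 7-hydroxy half (rings A, B, C), double-primed for the 5,7-dihydroxy half (rings A'', B'', C'').

## Analysis of the target

Compound 21 is a 3,3''-linked biflavanone. A 7,4'-dihydroxyflavanone half and a 5,7,4'-trihydroxyflavanone half are joined by a single bond between the two tertiary carbons C3 and C3''. The four stereocentres C2, C3, C3'' and C2'' are contiguous and configured 2S,3R,2''S,3''R. H2/H3 and H2''/H3'' are trans in both pyranone rings, and the two halves have the same sense, so 21 is the C2-like and not the meso-like diastereomer of a pseudo-symmetric dimer. The halves differ in constitution only by the 5''-hydroxyl, so a route through a symmetric intermediate would later have to tell two nearly identical ends apart. Every stereocentre is labile. C3 and C3'' are enolisable ketone alpha carbons, and C2 and C2'' are benzylic aryl ether carbons beta to a ketone, which base can open by retro-oxa-Michael reaction to the 2'-hydroxychalcone. The five free phenols rule out harsh deprotection. The difficulty is therefore threefold: the hindered C3–C3'' bond, the differentiation of the two aryl ketones, and four epimerisable centres in one absolute sense. The route rests on two facts. C4–C3–C3''–C4'' is a succinyl unit, and ring A'' together with C4'' is a 2,4,6-trihydroxyphenyl ketone, the aromatised form of a 3,5,7-trioxo ester chain attached to C4''. Ring A'' can therefore be closed last by forming C4a''–C8a'', and the symmetric trihydroxyphenyl ketone then cyclises onto C2'' without a regiochemical question.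

## Retrosynthetic reasoning

Protecting groups. Acid opens neither pyranone ring, whereas base does, so the last operation should be acidic. The three phenols that must be masked on the way (O7, O4', O4''') are carried as methoxymethyl acetals, and 21 is traced back to 20. The 5''- and 7''-hydroxyls never need protection, because they do not exist until two steps from the end.

Ring C''. The O1''–C2'' bond of 20 is cut (retro-oxa-Michael), giving the 2',4',6'-trihydroxychalcone 19 with ring C intact. Both ortho hydroxyls of 19 are equivalent, so only the facial sense at C2'' and the configuration at C3'' have to be controlled. The forward closure uses a chiral bifunctional base for C2'' and equilibration to trans for C3''.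

Ring A'' (the disconnection that carries the plan). The C4a''–C8a'' bond of 19 is cut, and the aromatic ring is unfolded into the open 3,5,7-trioxo ester chain of 18. Cutting here, and not at the aryl–carbonyl bond C4''–C4a'', means that only one aryl ketone (C4) is present during all earlier steps. The two ends of the succinyl unit are thus different by construction. The forward reaction is a Claisen cyclisation of the chain under a magnesium alkoxide. It must prefer the Claisen mode to the aldol mode and must leave C2 and C3 untouched.

The chain. In 18 the bond between C4'' and the first chain methylene is cut. This leads to the carboxylic acid 14 and to the six-carbon diketo ester 15, which reacts as its trienolate 16 with the activated acid 17. The acid must be set free and activated without base or strong acid, so it is carried as an allyl ester (13) and released by a zerovalent palladium catalyst.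

Ring C. The O1–C2 bond of 13 is cut, giving the 2'-hydroxychalcone 12. The forward oxa-Michael addition is the one point where the absolute configuration enters. A chiral bifunctional thiourea sets C2, and C3 follows by equilibration to the 2,3-trans arrangement.

The second benzylidene. The C2=C3 double bond of 12 is cut (retro-aldol condensation) to the ketone 9 and the aldehyde 10. In the forward sense the aldolate closes onto the ester and opens again by elimination (Stobbe pathway). The C–C bond formation is then irreversible and the acid 11 is released, which is then only re-esterified to 12.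

The first benzylidene. The C2''=C3'' double bond of 9 is cut back through 8 to the enol lactone 7, and from there to the keto acid 3 and the aldehyde 4. The enol lactone 6 masks the ketone alpha carbon (the future C3). Only the carbon next to the carboxyl (the future C3'') can then condense with the acetylated aldehyde 5, which settles which benzylidene goes where.

The succinyl unit. The C4–C4a bond of 3 is cut to resorcinol 1 and succinic anhydride 2. A Friedel–Crafts acylation opens the anhydride once and thereby desymmetrises the four-carbon unit in the first step.

## Alternatives that were turned down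

Alternative 1: The C3–C3'' bond is cut together with both benzylic C–O bonds, which leads back to two molecules of 4-hydroxycinnamic acid A1. Forward, a one-electron oxidant gives the phenoxyl radical of A1, and two radicals couple through their beta carbons (the future C3 and C3''). Each carboxylate then adds to the quinone methide of the other half and closes the cis-fused bis-lactone A2.
- For it: one operation from a cheap acid makes the hindered central bond and fixes the relative configuration of all four carbons. Nothing in the chosen route matches that economy.
- Against it: A2 is C2-symmetric with two identical lactone carbonyls, whereas 21 needs a 2,4-dioxygenated aryl ketone at one end and a 2,4,6-trioxygenated one at the other. Two different aryl nucleophiles would have to be added one at a time to equivalent sites, with statistical losses and over-addition.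
- Against it: in A2 each benzylic oxygen is acylated by the carboxyl of the other half. After the aryl additions each pyranone ring must be closed by turning a benzylic carbinol into an aryl ether with inversion. A 4-hydroxybenzylic carbinol beta to a ketone ionises to a quinone methide or dehydrates far more readily than it is substituted.
- Against it: radical coupling also occurs at the ortho carbon and at oxygen, and gives racemic material.
- Comparison: A2 is reached faster than any intermediate of the chosen route, but the two ends and the two C2–O bonds remain unsolved. The chosen route starts from a succinyl unit that is unsymmetrical from step 1 and makes both ring C–O bonds by conjugate addition.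

Alternative 2: Both aryl–carbonyl bonds, C4–C4a and C4''–C4a'', are cut. This leads to the succinic diacid A3, which already carries both benzylic aryl ethers and all four stereocentres. Forward, both carboxyls of A3 are activated, and each acylium ion attacks the ring carbon ortho to its ether oxygen, closing both pyranone rings to A4.
- For it: this is the classical chroman-4-one closure and forms both rings in one flask. Both aryl ethers are activated and the 3,5-dimethoxyphenoxy ring is symmetric. No polyketone is handled and no base ever meets a finished flavanone. On these points it is stronger than the chosen route.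
- Against it: the stereochemical problem is only moved. A3, with four contiguous centres of which two are benzylic aryl ethers, is as hard to make as 21.
- Against it: beta-aryloxy acylium ions lose the phenol by beta-elimination, and benzylic aryl ethers ionise in the acid required, so C2 and C2'' are at risk exactly when the rings close. The 3-methoxyphenoxy ring can also close ortho to its methoxy group.
- Against it: A4 still carries three aryl methyl ethers. Their cleavage needs a strong Lewis acid, under which flavanones open and epimerise.
- Comparison: fewer but harsher operations at the ring-forming stage. The chosen route keeps the 5''- and 7''-hydroxyls free from the moment they are made, uses acetals that leave with dilute acid, and sets each pair of centres in a ring closure that is trans by thermodynamics.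

Alternative 3: The C2–C3 and C2''–C3'' bonds are cut, giving the unsymmetrical 1,4-diketone A5 and two equivalents of aldehyde 10. Forward, both ketones of A5 become Z boron enolates and each adds to 10 through a chair transition state. The syn,syn bis-aldol A6 then has all four stereocentres, but the carbinols C2 and C2'' are inverted. Removal of the allyl groups and a double Mitsunobu etherification would close both rings with inversion.
- For it: the most convergent plan, with two C–C bonds and four stereocentres in one flask. It is clearly shorter than the chosen route.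
- Against it: a 1,4-diketone under a Lewis-acidic boron triflate and an amine is prone to Paal–Knorr cyclodehydration. The 2,6-dioxygenated aryl ketone is twisted and hindered and will not enolise like the other one.
- Against it: the second aldol must be selective with respect to the centre just made across C3–C3'' (like versus unlike), and the substrate offers no handle for this. The absolute sense would rest on chiral boron ligands, which control aryl ketones poorly.
- Against it: two Mitsunobu closures at 4-alkoxybenzylic beta-keto carbinols invite elimination to the chalcones and ionisation, which would erase C2 and C2''.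
- Comparison: stronger in step count and convergence, weaker in control. In the chosen route each stereocentre is set in its own event, the two alpha centres can be corrected by equilibration, and no benzylic carbinol is substituted.

Key step: step 11

Assumption: the cinchona thiourea TU, the N-[3,5-bis(trifluoromethyl)phenyl]thiourea of 9-amino-9-deoxy-9-epi-quinidine or -quinine, is taken to be whichever pseudoenantiomer delivers the drawn sense of ring closure in each of steps 8 and 12.

## Route

Step 1
Reactants: 1 resorcinol; 2 succinic anhydride
Product: 3 4-(2,4-dihydroxyphenyl)-4-oxobutanoic acid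
Conditions: AlCl3 (3 equiv), PhNO2, 0 to 60 °C; ice/aq. HCl
Reagents that add atoms: none
Why: Friedel–Crafts acylation; the anhydride opens at one carbonyl, so the succinyl unit is desymmetrised at once, and resorcinol reacts at C4 (ortho to one hydroxyl, para to the other), after which the acyl group deactivates the ring against a second acylation.

Step 2
Reactants: 3 4-(2,4-dihydroxyphenyl)-4-oxobutanoic acid; 4 4-hydroxybenzaldehyde
Product: 7 (E)-3-(4-acetoxybenzylidene)-5-(2,4-diacetoxyphenyl)furan-2(3H)-one, via 4-acetoxybenzaldehyde 5 (not isolated), via 5-(2,4-diacetoxyphenyl)furan-2(3H)-one 6 (not isolated)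
Conditions: Ac2O, NaOAc, 100 °C
Reagents that add atoms: acetic anhydride, CC(=O)OC(C)=O
Why: Perkin-type condensation of a beta-aroylpropionic acid: the anhydride acetylates the phenols and cyclodehydrates the keto acid to the enol lactone 6, whose C3 methylene (the future C3'') is the only acidic position left and condenses with 5. The ketone alpha carbon (the future C3) is masked as the enol ether carbon, which is the source of the regiocontrol, and the E alkene (aryl anti to the lactone carbonyl) is the thermodynamic product.

Step 3
Reactants: 7 (E)-3-(4-acetoxybenzylidene)-5-(2,4-diacetoxyphenyl)furan-2(3H)-one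
Product: 8 methyl (E)-4-(2,4-dihydroxyphenyl)-2-(4-hydroxybenzylidene)-4-oxobutanoate
Conditions: K2CO3, MeOH, 0 °C to rt; aq. HCl work-up
Reagents that add atoms: methanol, CO
Why: Transesterification: methoxide opens the activated enol lactone to the methyl ester and the aryl ketone and cleaves the three aryl acetates. The alkene is not involved, so its E geometry (aryl cis to the CH2 group) is kept.

Step 4
Reactants: 8 methyl (E)-4-(2,4-dihydroxyphenyl)-2-(4-hydroxybenzylidene)-4-oxobutanoate
Product: 9 methyl (E)-4-[2-hydroxy-4-(methoxymethoxy)phenyl]-2-[4-(methoxymethoxy)benzylidene]-4-oxobutanoate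
Conditions: MOMCl (2.2 equiv), i-Pr2NEt, CH2Cl2, 0 °C to rt
Reagents that add atoms: chloromethyl methyl ether, COCCl
Why: O-Alkylation of phenols (acetal formation); the two free phenols react, while the hydroxyl ortho to the ketone is held in an intramolecular hydrogen bond and stays free, as it must for the later ring closure.

Step 5
Reactants: 4 4-hydroxybenzaldehyde
Product: 10 4-(methoxymethoxy)benzaldehyde
Conditions: MOMCl, i-Pr2NEt, CH2Cl2, 0 °C to rt
Reagents that add atoms: chloromethyl methyl ether, COCCl
Why: O-Alkylation of a phenol; the free phenoxide would deactivate the aldehyde in the base-mediated condensation of step 6.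

Step 6
Reactants: 9 methyl (E)-4-[2-hydroxy-4-(methoxymethoxy)phenyl]-2-[4-(methoxymethoxy)benzylidene]-4-oxobutanoate; 10 4-(methoxymethoxy)benzaldehyde
Product: 11 (2E,3E)-3-[2-hydroxy-4-(methoxymethoxy)benzoyl]-2-[4-(methoxymethoxy)benzylidene]-4-[4-(methoxymethoxy)phenyl]but-3-enoic acid
Conditions: KOt-Bu (3.5 equiv), t-BuOH–THF, 0 °C to rt; cold 1 M HCl to pH 3
Reagents that add atoms: none
Why: Stobbe-type aldol condensation: the dienolate of 9 adds through C3 (alpha to the ketone) to 10, the aldolate lactonises onto the methyl ester, and the lactone opens by E1cB elimination, which makes the condensation irreversible, places the aryl anti to the aroyl group as in Stobbe half-esters, and releases the ester arm as the carboxylate. Cold acidification returns the open 2'-hydroxychalcone, the form that is stable as the phenoxide in strong base.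

Step 7
Reactants: 11 (2E,3E)-3-[2-hydroxy-4-(methoxymethoxy)benzoyl]-2-[4-(methoxymethoxy)benzylidene]-4-[4-(methoxymethoxy)phenyl]but-3-enoic acid
Product: 12 allyl (2E,3E)-3-[2-hydroxy-4-(methoxymethoxy)benzoyl]-2-[4-(methoxymethoxy)benzylidene]-4-[4-(methoxymethoxy)phenyl]but-3-enoate
Conditions: allyl bromide, KHCO3, DMF, rt
Reagents that add atoms: allyl bromide, C=CCBr
Why: SN2 O-alkylation of the carboxylate; hydrogencarbonate deprotonates only the carboxylic acid, so the chelated phenol is neither allylated nor turned into the phenoxide that would close ring C without control. The allyl ester is chosen because it can later be removed without base or acid.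

Step 8
Reactants: 12 allyl (2E,3E)-3-[2-hydroxy-4-(methoxymethoxy)benzoyl]-2-[4-(methoxymethoxy)benzylidene]-4-[4-(methoxymethoxy)phenyl]but-3-enoate
Product: 13 allyl (E)-2-[(2S,3R)-7-(methoxymethoxy)-2-[4-(methoxymethoxy)phenyl]-4-oxochroman-3-yl]-3-[4-(methoxymethoxy)phenyl]acrylate
Conditions: cinchona thiourea TU (20 mol%, pseudoenantiomer chosen for the configuration of 13), toluene, 0 °C to rt
Reagents that add atoms: none
Why: Organocatalytic enantioselective intramolecular oxa-Michael addition (6-endo-trig) of a 2'-hydroxychalcone: the quinuclidine nitrogen activates the phenol and the thiourea binds the enone carbonyl, so the oxygen adds to one face of C2 and sets 2S. C3, made acidic by the ketone and the adjacent alkene, equilibrates under the same amine to the 2,3-trans diequatorial arrangement (3R) by thermodynamic control.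

Step 9
Reactants: 13 allyl (E)-2-[(2S,3R)-7-(methoxymethoxy)-2-[4-(methoxymethoxy)phenyl]-4-oxochroman-3-yl]-3-[4-(methoxymethoxy)phenyl]acrylate
Product: 14 (E)-2-[(2S,3R)-7-(methoxymethoxy)-2-[4-(methoxymethoxy)phenyl]-4-oxochroman-3-yl]-3-[4-(methoxymethoxy)phenyl]acrylic acid
Conditions: Pd(PPh3)4 (5 mol%), PhNHMe, THF, rt
Reagents that add atoms: none
Why: Tsuji–Trost-type deallylation: zerovalent palladium ionises the allyl ester to a pi-allyl complex, which the weakly basic aniline captures. The acid is set free at neutral pH, so neither the acetals nor the base-labile O1–C2 bond is touched.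

Step 10
Reactants: 14 (E)-2-[(2S,3R)-7-(methoxymethoxy)-2-[4-(methoxymethoxy)phenyl]-4-oxochroman-3-yl]-3-[4-(methoxymethoxy)phenyl]acrylic acid; 15 methyl 3,5-dioxohexanoate
Product: 18 methyl (E)-8-[(2S,3R)-7-(methoxymethoxy)-2-[4-(methoxymethoxy)phenyl]-4-oxochroman-3-yl]-9-[4-(methoxymethoxy)phenyl]-3,5,7-trioxonon-8-enoate, via the trilithium trienolate 16 (not isolated), via the N-acylimidazole 17 (not isolated)
Conditions: 14, CDI, THF, rt; added at −78 °C to 16 [15 (3.3 equiv), LiN(i-Pr)2 (10 equiv), THF, 0 °C]; AcOH quench at −78 °C
Reagents that add atoms: none
Why: Claisen-type C-acylation of a polyanion: the terminal carbanion of 16, its most nucleophilic site, attacks the acyl imidazole 17, which is far more electrophilic than the hindered, para-oxygenated C4 ketone, and the product is held as its polyenolate until the cold acidic quench. The excess of 16 covers the imidazole N–H and the acidic methylene of the product, and −78 °C with inverse addition keeps proton abstraction from C3 and ring opening slow.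

Step 11
Reactants: 18 methyl (E)-8-[(2S,3R)-7-(methoxymethoxy)-2-[4-(methoxymethoxy)phenyl]-4-oxochroman-3-yl]-9-[4-(methoxymethoxy)phenyl]-3,5,7-trioxonon-8-enoate
Product: 19 (2S,3R)-7-(methoxymethoxy)-2-[4-(methoxymethoxy)phenyl]-3-[(E)-1-[4-(methoxymethoxy)phenyl]-3-oxo-3-(2,4,6-trihydroxyphenyl)prop-1-en-2-yl]chroman-4-one
Conditions: Mg(OMe)2 (4 equiv), MeOH, rt; cold 0.5 M HCl
Reagents that add atoms: none
Why: Biomimetic Claisen (Dieckmann-type) cyclisation of a 3,5,7-triketo ester, the reaction by which chalcone synthase builds this ring and a known laboratory route to acylphloroglucinols. Mg(OMe)2 turns the chain into its magnesium polyenolate; the carbon next to C4'' (the future C4a'') attacks the ester carbonyl (the future C8a'') in a 6-exo-trig closure, methoxide leaves, and the 2-acylcyclohexane-1,3,5-trione enolises irreversibly to the 2,4,6-trihydroxyphenyl ketone, ring A''. No stereocentre is formed. The step needs the Claisen mode and not the aldol mode, in which the ester alpha carbon would attack the C4'' carbonyl and give a resorcylate: magnesium chelation of the beta-keto ester end keeps the ester electrophilic and the chain folded, and here the C4'' carbonyl is cross-conjugated and shielded by the fully substituted C3'' with its aryl and chromanyl groups. The step also needs C2 and C3 to stay intact: the chain methylenes are many orders of magnitude more acidic than H3, so the base is consumed by the chain and the polyanion resists further deprotonation, and epimerisation at C3 alone would return to the trans isomer. Conjugate additions of the chain enolate or of methoxide to the C2''=C3'' enone are reversible, whereas aromatisation is not. As a polyphenoxide the product enone is a poor acceptor, so ring C'' should stay open until the cold acidic quench.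

Step 12
Reactants: 19 (2S,3R)-7-(methoxymethoxy)-2-[4-(methoxymethoxy)phenyl]-3-[(E)-1-[4-(methoxymethoxy)phenyl]-3-oxo-3-(2,4,6-trihydroxyphenyl)prop-1-en-2-yl]chroman-4-one
Product: 20 (2S,3R,2''S,3''R)-5'',7''-dihydroxy-7-(methoxymethoxy)-2,2''-bis[4-(methoxymethoxy)phenyl]-3,3''-bichroman-4,4''-dione
Conditions: cinchona thiourea TU (20 mol%, pseudoenantiomer chosen for the 2''S configuration of 20), THF–toluene, −20 to 0 °C
Reagents that add atoms: none
Why: Catalyst-controlled intramolecular oxa-Michael addition (6-endo-trig); the two ortho hydroxyls are equivalent, so there is no regiochemical choice, and the catalyst directs the oxygen to the face of C2'' that gives 2''S. C3'' is set by protonation of the enol and equilibrates to the 2'',3''-trans arrangement (3''R), at the latest under the acid of step 13.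

Step 13
Reactants: 20 (2S,3R,2''S,3''R)-5'',7''-dihydroxy-7-(methoxymethoxy)-2,2''-bis[4-(methoxymethoxy)phenyl]-3,3''-bichroman-4,4''-dione
Product: 21 (2S,3R,2''S,3''R)-7,5'',7''-trihydroxy-2,2''-bis(4-hydroxyphenyl)-3,3''-bichroman-4,4''-dione
Conditions: 3 M HCl, MeOH, 50 °C
Reagents that add atoms: none
Why: Acid-catalysed acetal cleavage (transacetalisation to methanol) frees the three phenols. Acid does not open the pyranone rings, so C2 and C2'' are kept, and any cis epimer at C3 or C3'' can relax to trans through the enol.

## Compound list

1 | resorcinol | Oc1cccc(O)c1 | starting material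
2 | succinic anhydride | O=C1CCC(=O)O1 | starting material
3 | 4-(2,4-dihydroxyphenyl)-4-oxobutanoic acid | OC(=O)CCC(=O)c1ccc(O)cc1O | intermediate
4 | 4-hydroxybenzaldehyde | O=Cc1ccc(O)cc1 | starting material
5 | 4-acetoxybenzaldehyde | CC(=O)Oc1ccc(C=O)cc1 | intermediate (not isolated)
6 | 5-(2,4-diacetoxyphenyl)furan-2(3H)-one | CC(=O)Oc1ccc(C2=CCC(=O)O2)c(OC(C)=O)c1 | intermediate (not isolated)
7 | (E)-3-(4-acetoxybenzylidene)-5-(2,4-diacetoxyphenyl)furan-2(3H)-one | CC(=O)Oc1ccc(/C=C2\C=C(c3ccc(OC(C)=O)cc3OC(C)=O)OC2=O)cc1 | intermediate
8 | methyl (E)-4-(2,4-dihydroxyphenyl)-2-(4-hydroxybenzylidene)-4-oxobutanoate | COC(=O)/C(=C/c1ccc(O)cc1)CC(=O)c1ccc(O)cc1O | intermediate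
9 | methyl (E)-4-[2-hydroxy-4-(methoxymethoxy)phenyl]-2-[4-(methoxymethoxy)benzylidene]-4-oxobutanoate | COC(=O)/C(=C/c1ccc(OCOC)cc1)CC(=O)c1ccc(OCOC)cc1O | intermediate
10 | 4-(methoxymethoxy)benzaldehyde | COCOc1ccc(C=O)cc1 | intermediate
11 | (2E,3E)-3-[2-hydroxy-4-(methoxymethoxy)benzoyl]-2-[4-(methoxymethoxy)benzylidene]-4-[4-(methoxymethoxy)phenyl]but-3-enoic acid | OC(=O)/C(=C/c1ccc(OCOC)cc1)/C(=C\c1ccc(OCOC)cc1)C(=O)c1ccc(OCOC)cc1O | intermediate
12 | allyl (2E,3E)-3-[2-hydroxy-4-(methoxymethoxy)benzoyl]-2-[4-(methoxymethoxy)benzylidene]-4-[4-(methoxymethoxy)phenyl]but-3-enoate | C=CCOC(=O)/C(=C/c1ccc(OCOC)cc1)/C(=C\c1ccc(OCOC)cc1)C(=O)c1ccc(OCOC)cc1O | intermediate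
13 | allyl (E)-2-[(2S,3R)-7-(methoxymethoxy)-2-[4-(methoxymethoxy)phenyl]-4-oxochroman-3-yl]-3-[4-(methoxymethoxy)phenyl]acrylate | O=C1c2ccc(OCOC)cc2O[C@H](c2ccc(OCOC)cc2)[C@H]1/C(=C\c1ccc(OCOC)cc1)C(=O)OCC=C | intermediate
14 | (E)-2-[(2S,3R)-7-(methoxymethoxy)-2-[4-(methoxymethoxy)phenyl]-4-oxochroman-3-yl]-3-[4-(methoxymethoxy)phenyl]acrylic acid | O=C1c2ccc(OCOC)cc2O[C@H](c2ccc(OCOC)cc2)[C@H]1/C(=C\c1ccc(OCOC)cc1)C(=O)O | intermediate
15 | methyl 3,5-dioxohexanoate | CC(=O)CC(=O)CC(=O)OC | starting material
16 | trilithium trienolate of methyl 3,5-dioxohexanoate | [Li+].[Li+].[Li+].C=C([O-])C=C([O-])C=C([O-])OC | intermediate (not isolated)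
17 | N-acylimidazole of 14, (2S,3R)-3-[(E)-3-(imidazol-1-yl)-1-[4-(methoxymethoxy)phenyl]-3-oxoprop-1-en-2-yl]-7-(methoxymethoxy)-2-[4-(methoxymethoxy)phenyl]chroman-4-one | O=C1c2ccc(OCOC)cc2O[C@H](c2ccc(OCOC)cc2)[C@H]1/C(=C\c1ccc(OCOC)cc1)C(=O)n1ccnc1 | intermediate (not isolated)
18 | methyl (E)-8-[(2S,3R)-7-(methoxymethoxy)-2-[4-(methoxymethoxy)phenyl]-4-oxochroman-3-yl]-9-[4-(methoxymethoxy)phenyl]-3,5,7-trioxonon-8-enoate | O=C1c2ccc(OCOC)cc2O[C@H](c2ccc(OCOC)cc2)[C@H]1/C(=C\c1ccc(OCOC)cc1)C(=O)CC(=O)CC(=O)CC(=O)OC | intermediate
19 | (2S,3R)-7-(methoxymethoxy)-2-[4-(methoxymethoxy)phenyl]-3-[(E)-1-[4-(methoxymethoxy)phenyl]-3-oxo-3-(2,4,6-trihydroxyphenyl)prop-1-en-2-yl]chroman-4-one | O=C1c2ccc(OCOC)cc2O[C@H](c2ccc(OCOC)cc2)[C@H]1/C(=C\c1ccc(OCOC)cc1)C(=O)c1c(O)cc(O)cc1O | intermediate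
20 | (2S,3R,2''S,3''R)-5'',7''-dihydroxy-7-(methoxymethoxy)-2,2''-bis[4-(methoxymethoxy)phenyl]-3,3''-bichroman-4,4''-dione | O=C1c2ccc(OCOC)cc2O[C@H](c2ccc(OCOC)cc2)[C@H]1[C@H]1C(=O)c2c(O)cc(O)cc2O[C@@H]1c1ccc(OCOC)cc1 | intermediate
21 | (2S,3R,2''S,3''R)-7,5'',7''-trihydroxy-2,2''-bis(4-hydroxyphenyl)-3,3''-bichroman-4,4''-dione | O=C1c2ccc(O)cc2O[C@H](c2ccc(O)cc2)[C@H]1[C@H]1C(=O)c2c(O)cc(O)cc2O[C@@H]1c1ccc(O)cc1 | target

## Step count and least certain steps

Total: 13 steps. Longest linear sequence: 12 steps (1, 2, 3, 4, 6, 7, 8, 9, 10, 11, 12, 13). Step 5 is a one-step side branch.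

Step 11 (key step). Three processes may interfere. The chain may close in the aldol sense, or lactonise to a 4-hydroxy-2-pyranone, if the magnesium chelate does not hold the ester end in place. Ring C may open by base-induced retro-oxa-Michael reaction with loss of the C2 configuration, because H3 is allylic as well as alpha to the ketone. The chain enolate may add irreversibly to the C2''=C3'' enone before aromatisation. Fallback, from 14 back to 21: ring A'' is taken from a preformed phloroglucinol nucleus instead of being closed from the chain. Acid 14 is converted with 1-chloro-N,N,2-trimethylprop-1-en-1-amine in CH2Cl2 into the acid chloride F1. 1,3,5-Tris(methoxymethoxy)benzene F2 (from the parent triphenol with MOMCl and i-Pr2NEt) is lithiated between two acetal oxygens with n-BuLi to the aryllithium F3 and transmetalated with ZnCl2 to the arylzinc chloride F4. Pd(PPh3)4-catalysed acyl cross-coupling (Negishi type) of F4 with F1, which leaves the C4 ketone alone, should give the hexa-acetal chalcone F5. HCl in MeOH then removes all six acetals and closes ring C'' under acid to 21, formed together with its 2''R,3''S diastereomer F6, which is removed by preparative HPLC.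

Step 12. The catalyst may fail to override the facial bias that the C3 stereocentre exerts on the C2''=C3'' alkene, or an uncatalysed closure of the very reactive trihydroxychalcone may compete. Either gives a mixture of the 2''S,3''R and 2''R,3''S series, and kinetic protonation may leave C3'' cis. Fallback, from 19 back to 21: closure and deprotection are merged under substrate and thermodynamic control. HCl in MeOH at 50 °C cyclises 19 and removes the acetals in one operation, and 21 is separated from the diastereomer F6 by preparative reversed-phase HPLC. The two are diastereomers, so no chiral phase is needed.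

Step 8. Facial selectivity may be poor, because the enone has no second carbonyl to anchor the thiourea, the 4-alkoxyphenyl group makes C2 a weak acceptor, and any Z isomer of the enone or any uncatalysed closure (already in steps 6 and 7) erodes the enantiomeric purity. Fallback, from 11 back to 14: resolution in place of catalysis. The chalcone acid 11 is cyclised without control (Et3N, EtOH, 60 °C) to the racemic 2,3-trans flavanone acid F7. F7 is resolved by fractional crystallisation of its salt with enantiopure 1-phenylethylamine. The hand of the amine is chosen so that the salt F8 of the 2S,3R acid is the less soluble one, and cold dilute acid returns 14. The unwanted enantiomer can be recycled by base-induced ring opening to 11. Steps 7 to 9 are then not needed.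

Step 10. Proton transfer from C3 to the strongly basic trienolate may be followed by beta-elimination of the ring phenoxide, which opens ring C and destroys C2. Addition of the carbanion to the C4 ketone and O-acylation of the enolate oxygens are further losses. Fallback, from 14 back to 18: a neutral C-acylation in place of the polyanion. Methyl 3,5-dioxohexanoate 15 is converted by stepwise enol silylation (Me3SiCl/Et3N, then twice LiN(i-Pr)2/Me3SiCl) into 1-methoxy-1,3,5-tris(trimethylsilyloxy)hexa-1,3,5-triene F9. This tris(silyl enol ether) is acylated at its terminal carbon by the acid chloride F1 (made from 14 as described for step 11) in CH2Cl2 at −78 °C to rt (Mukaiyama-type acylation). Mild aqueous work-up cleaves the remaining silyl enol ethers and gives 18 without the flavanone meeting a base.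

## Further compounds

F1 | step 11 | acid chloride of 14, (E)-2-[(2S,3R)-7-(methoxymethoxy)-2-[4-(methoxymethoxy)phenyl]-4-oxochroman-3-yl]-3-[4-(methoxymethoxy)phenyl]acryloyl chloride | O=C1c2ccc(OCOC)cc2O[C@H](c2ccc(OCOC)cc2)[C@H]1/C(=C\c1ccc(OCOC)cc1)C(Cl)=O
F2 | step 11 | 1,3,5-tris(methoxymethoxy)benzene | COCOc1cc(OCOC)cc(OCOC)c1
F3 | step 11 | [2,4,6-tris(methoxymethoxy)phenyl]lithium | [Li]c1c(OCOC)cc(OCOC)cc1OCOC
F4 | step 11 | [2,4,6-tris(methoxymethoxy)phenyl]zinc chloride | COCOc1cc(OCOC)c([Zn]Cl)c(OCOC)c1
F5 | step 11 | (2S,3R)-7-(methoxymethoxy)-2-[4-(methoxymethoxy)phenyl]-3-[(E)-1-[4-(methoxymethoxy)phenyl]-3-oxo-3-[2,4,6-tris(methoxymethoxy)phenyl]prop-1-en-2-yl]chroman-4-one | O=C1c2ccc(OCOC)cc2O[C@H](c2ccc(OCOC)cc2)[C@H]1/C(=C\c1ccc(OCOC)cc1)C(=O)c1c(OCOC)cc(OCOC)cc1OCOC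
F6 | step 12 | (2S,3R,2''R,3''S)-7,5'',7''-trihydroxy-2,2''-bis(4-hydroxyphenyl)-3,3''-bichroman-4,4''-dione, the C2''/C3'' diastereomer of 21 | O=C1c2ccc(O)cc2O[C@H](c2ccc(O)cc2)[C@H]1[C@@H]1C(=O)c2c(O)cc(O)cc2O[C@H]1c1ccc(O)cc1
F7 | step 8 | racemic 2,3-trans (E)-2-[7-(methoxymethoxy)-2-[4-(methoxymethoxy)phenyl]-4-oxochroman-3-yl]-3-[4-(methoxymethoxy)phenyl]acrylic acid (both enantiomers written) | O=C1c2ccc(OCOC)cc2O[C@H](c2ccc(OCOC)cc2)[C@H]1/C(=C\c1ccc(OCOC)cc1)C(=O)O.O=C1c2ccc(OCOC)cc2O[C@@H](c2ccc(OCOC)cc2)[C@@H]1/C(=C\c1ccc(OCOC)cc1)C(=O)O
F8 | step 8 | 1-phenylethylammonium salt of the 2S,3R acid 14 (configuration of the enantiopure amine not encoded in the SMILES) | O=C1c2ccc(OCOC)cc2O[C@H](c2ccc(OCOC)cc2)[C@H]1/C(=C\c1ccc(OCOC)cc1)C(=O)[O-].CC([NH3+])c1ccccc1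
F9 | step 10 | 1-methoxy-1,3,5-tris(trimethylsilyloxy)hexa-1,3,5-triene (enol ether geometry not defined) | COC(O[Si](C)(C)C)=CC(O[Si](C)(C)C)=CC(=C)O[Si](C)(C)C
A1 | alternative 1 | 4-hydroxycinnamic acid | O=C(O)/C=C/c1ccc(O)cc1
A2 | alternative 1 | (3R,3aR,6R,6aR)-3,6-bis(4-hydroxyphenyl)tetrahydrofuro[3,4-c]furan-1,4-dione | O=C1O[C@@H](c2ccc(O)cc2)[C@H]2[C@@H]1[C@H](c1ccc(O)cc1)OC2=O
A3 | alternative 2 | 2-[(4-acetoxyphenyl)(3-methoxyphenoxy)methyl]-3-[(4-acetoxyphenyl)(3,5-dimethoxyphenoxy)methyl]succinic acid, configured as in 21 | COc1cccc(c1)O[C@H](c1ccc(OC(C)=O)cc1)[C@H](C(=O)O)[C@@H](C(=O)O)[C@H](Oc1cc(OC)cc(OC)c1)c1ccc(OC(C)=O)cc1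
A4 | alternative 2 | 7,5'',7''-tri-O-methyl-4',4'''-di-O-acetyl derivative of 21 | O=C1c2ccc(OC)cc2O[C@H](c2ccc(OC(C)=O)cc2)[C@H]1[C@H]1C(=O)c2c(OC)cc(OC)cc2O[C@@H]1c1ccc(OC(C)=O)cc1
A5 | alternative 3 | 1-[2-(allyloxy)-4-(methoxymethoxy)phenyl]-4-[2-(allyloxy)-4,6-bis(methoxymethoxy)phenyl]butane-1,4-dione | O=C(CCC(=O)c1c(OCC=C)cc(OCOC)cc1OCOC)c1ccc(OCOC)cc1OCC=C
A6 | alternative 3 | syn,syn bis-aldol of A5 with two molecules of 10, 3R,3''R with inverted carbinols at C2 and C2'' | O=C(c1ccc(OCOC)cc1OCC=C)[C@@H]([C@@H](O)c1ccc(OCOC)cc1)[C@H]([C@@H](O)c1ccc(OCOC)cc1)C(=O)c1c(OCC=C)cc(OCOC)cc1OCOC
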